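**Retrosynthetic overview**
1. Target 22 ⇐ acid opening of a 3α,4α-epoxide at C4 (last step) ⇐ tin-directed angeloylation of O-10 ⇐ 8,10-anti diol by hydroxyl-directed reduction of a C8 enone.
2. C8–C9 bond ⇐ addition of a C9 organolithium (C10 stereocentre bought in D-glycerate acetonide ester 12) to the lactone carbonyl of 11, which already carries the O-5 angelate.
3. Lactone 9 ⇐ oxidative lactonisation of keto acid 7 (C8 carboxylate onto C6, placing O-6 cis to the side chain); 5-OH ⇐ Luche reduction; epoxide ⇐ nucleophilic epoxidation of (S)-carvone 1.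
4. Key step: the C8–O bond, which becomes the handle for both lactonisation and fragment union, is made from the isopropenyl methyl with SeO2 by an ene reaction followed by the [2,3]-sigmatropic rearrangement of allylseleninic acid 3.
5. Rings: the cyclohexane is bought with 1; the oxirane (step 1) and the γ-lactone (step 4) are temporary and are opened in steps 13 and 10.

Labels used (one assumption on naming): ring C1 (bears the side chain) to C6, methyl C15 on C4, side chain C7(=C14H2)–C8–C9–C10–C11(C12)(C13); β = ring face of the C1 side chain, α = face of H-1; "bisabol" names use these labels; angeloyl = (Z)-2-methylbut-2-enoyl.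

Step 1
Reactants: 1 (S)-(+)-carvone
Product: 2 trans-carvone epoxide (1S,4S,6S)-1-methyl-4-(prop-1-en-2-yl)-7-oxabicyclo[4.1.0]heptan-2-one (3α,4α-epoxide)
Conditions: H2O2 (30% aq.), NaOH (cat.), MeOH, 0 °C
Reagents that add atoms: hydrogen peroxide, OO
Why: Weitz–Scheffer nucleophilic epoxidation attacks only the enone, with hydroperoxide adding to C3 on the face opposite the C1 isopropenyl group, which sets C3 and C4 as the α-epoxide.

Step 2
Reactants: 2 trans-carvone epoxide
Product: 5 (1S,4S,6S)-4-(3-hydroxyprop-1-en-2-yl)-1-methyl-7-oxabicyclo[4.1.0]heptan-2-one, via allylseleninic acid 3 (not isolated), via allyl selenoxylate ester 4 (not isolated)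
Conditions: SeO2 (0.3 equiv), t-BuOOH, CH2Cl2, rt
Reagents that add atoms: selenium dioxide, O=[Se]=O (catalytic oxygen carrier); tert-butyl hydroperoxide, CC(C)(C)OO (terminal oxidant)
Why: Riley–Sharpless allylic oxidation, in which the ene reaction of SeO2 takes a methyl hydrogen of the isopropenyl group (CH3 preferred over the ring CH) and the [2,3]-sigmatropic rearrangement of 3 forms the C8–O bond of 4, which is hydrolysed to 5 without touching a stereocentre.

Step 3
Reactants: 5 the 8-hydroxy epoxy ketone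
Product: 7 2-[(1S,3S,6S)-6-methyl-5-oxo-7-oxabicyclo[4.1.0]heptan-3-yl]prop-2-enoic acid, via enal 6 (not isolated)
Conditions: 2,2,6,6-tetramethylpiperidin-1-oxyl (cat.), PhI(OAc)2, CH2Cl2, rt; then NaClO2, NaH2PO4, 2-methyl-2-butene, t-BuOH/H2O, 0 °C → rt
Reagents that add atoms: sodium chlorite, [Na+].[O-]Cl=O
Why: Oxoammonium oxidation of the primary allylic alcohol to enal 6 followed by Pinnick oxidation gives the acrylic acid under conditions that leave the epoxy ketone and all stereocentres alone.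

Step 4
Reactants: 7 the epoxy keto acid
Product: 9 (1R,3S,4S,6S)-3α,4α-epoxy-5-oxo 8,6β-lactone (cis-fused α-methylene-γ-butyrolactone), via 6α-iodanyl ketone 8 (not isolated)
Conditions: PhI(OH)OTs, MeCN, 40 °C
Reagents that add atoms: none
Why: Moriarty-type oxidative lactonisation of a 5-oxo acid, in which the trivalent iodine reagent binds the C5 enol at C6 on the face away from the C1 substituent and the carboxylate displaces PhI intramolecularly with inversion (SN2), so O-6 ends cis to C1–C7 and C6 is set.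

Step 5
Reactants: 9 the keto lactone
Product: 10 (1R,3S,4R,5S,6S)-3α,4α-epoxy-5β-hydroxy 8,6β-lactone
Conditions: NaBH4, CeCl3·7H2O, MeOH, −78 °C
Reagents that add atoms: none
Why: Luche reduction delivers hydride to the C5 ketone from the convex α-face of the cis-fused bicycle, anti to the axial C6–O bond (polar Felkin–Anh), giving the equatorial 5β-alcohol, while CeCl3 suppresses 1,4-reduction of the α-methylene lactone.

Step 6
Reactants: 10 the 5β-hydroxy lactone
Product: 11 (1R,3S,4S,5S,6S)-5β-angeloyloxy-3α,4α-epoxy 8,6β-lactone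
Conditions: angelic acid, 2,4,6-trichlorobenzoyl chloride, Et3N, toluene, rt; then 10, 75 °C
Reagents that add atoms: angelic acid, C/C=C(/C)C(=O)O
Why: Yamaguchi esterification through the mixed anhydride without DMAP acylates the only free hydroxyl with retention at C5 and without Z to E isomerisation of the angelate.

Step 7
Reactants: 12 methyl (R)-2,2-dimethyl-1,3-dioxolane-4-carboxylate
Product: 13 (R)-2-(2,2-dimethyl-1,3-dioxolan-4-yl)propan-2-ol
Conditions: MeMgBr (3 equiv), THF, 0 °C → rt; aq. NH4Cl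
Reagents that add atoms: methylmagnesium bromide, C[Mg]Br
Why: Double Grignard addition to the ester builds the C11 dimethyl carbinol and leaves the bought stereocentre (later C10) untouched.

Step 8
Reactants: 13 the acetonide alcohol
Product: 14 (R)-3-methylbutane-1,2,3-triol
Conditions: AcOH/H2O (4:1), 40 °C
Reagents that add atoms: none
Why: Acid-catalysed acetal hydrolysis frees the 1,2-diol without affecting the stereocentre.

Step 9
Reactants: 14 the triol
Product: 15 (S)-1-iodo-3-methylbutane-2,3-diol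
Conditions: I2, PPh3, imidazole, THF, 0 °C
Reagents that add atoms: iodine, II
Why: Garegg–Samuelsson (Appel-type) iodination is selective for the primary hydroxyl, and the descriptor changes to S only through CIP priority, not geometry.

Step 10
Reactants: 11 the angeloyloxy lactone; 15 the iodo diol
Product: 18 (1R,3S,4S,5S,6S,10R)-5-angeloyloxy-3,4-epoxy-6,10,11-trihydroxybisabol-7(14)-en-8-one, via trilithiated diol 16 (not isolated), via lithium hemiketal 17 (not isolated)
Conditions: 15 (1.4 equiv), MeLi (2.8 equiv), THF, −78 °C; t-BuLi (2.8 equiv), −78 °C; then 11, −78 °C; AcOH quench at −78 °C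
Reagents that add atoms: none
Why: Iodine–lithium exchange on the dilithium dialkoxide gives β-oxido organolithium 16, whose 1,2-addition to the strained lactone carbonyl (much faster than to the hindered angelate) stops at hemiketal 17 and releases the enone and the 6β-hydroxyl on quench, with C10 carried in from 15 and no new stereocentre formed.

Step 11
Reactants: 18 the β-hydroxy enone
Product: 19 (1R,3S,4S,5S,6S,8R,10R)-5-angeloyloxy-3,4-epoxybisabol-7(14)-ene-6,8,10,11-tetraol
Conditions: Me4NBH(OAc)3, MeCN/AcOH (1:1), −30 °C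
Reagents that add atoms: none
Why: Evans–Saksena reduction, in which the C10 hydroxyl binds boron and delivers hydride intramolecularly through a chair transition state, gives the 8,10-anti diol and sets C8 as R.

Step 12
Reactants: 19 the tetraol
Product: 21 (1R,3S,4S,5S,6S,8R,10R)-5,10-bis(angeloyloxy)-3,4-epoxybisabol-7(14)-ene-6,8,11-triol, via 10,11-O-dibutylstannylene acetal 20 (not isolated)
Conditions: Bu2SnO (1.05 equiv), toluene, 80 °C, 4 Å molecular sieves; then angelic anhydride, THF, 0 °C → rt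
Reagents that add atoms: angelic anhydride, C/C=C(/C)C(=O)OC(=O)/C(C)=C\C
Why: Tin-mediated regioselective acylation, in which Bu2SnO forms the five-membered stannylene of the only vicinal diol (O-10/O-11) and the activated, less hindered secondary O-10 is acylated under neutral conditions while the isolated 6- and 8-hydroxyls stay free.

Step 13
Reactants: 21 the bis-angelate epoxide
Product: 22 (1R,3S,4R,5S,6S,8R,10R)-5,10-bis(angeloyloxy)bisabol-7(14)-ene-3,4,6,8,11-pentaol (CNP0108485.1)
Conditions: HClO4 (cat.), THF/H2O (2:1), 0 °C → rt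
Reagents that add atoms: water, O
Why: Acid-catalysed epoxide hydrolysis with attack at the tertiary C4 anti to the epoxide oxygen (Markovnikov and trans-diaxial, Fürst–Plattner) inverts C4 to the 4β-alcohol and leaves the 3α-oxygen in place.

**Compound list**
1 | (S)-(+)-carvone | CC1=CC[C@@H](CC1=O)C(C)=C | starting material
2 | trans-carvone epoxide, (1S,4S,6S)-1-methyl-4-(prop-1-en-2-yl)-7-oxabicyclo[4.1.0]heptan-2-one | C=C(C)[C@H]1C[C@@H]2O[C@]2(C)C(=O)C1 | intermediate
3 | allylseleninic acid, 2-[(1S,3S,6S)-6-methyl-5-oxo-7-oxabicyclo[4.1.0]heptan-3-yl]prop-2-ene-1-seleninic acid | C=C(C[Se](=O)O)[C@H]1C[C@@H]2O[C@]2(C)C(=O)C1 | intermediate (not isolated)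
4 | allyl selenoxylate ester (O-bound divalent selenium ester of 5 formed in the [2,3] shift) | C=C(CO[Se]O)[C@H]1C[C@@H]2O[C@]2(C)C(=O)C1 | intermediate (not isolated)
5 | (1S,4S,6S)-4-(3-hydroxyprop-1-en-2-yl)-1-methyl-7-oxabicyclo[4.1.0]heptan-2-one | C=C(CO)[C@H]1C[C@@H]2O[C@]2(C)C(=O)C1 | intermediate
6 | enal, 2-[(1S,3S,6S)-6-methyl-5-oxo-7-oxabicyclo[4.1.0]heptan-3-yl]prop-2-enal | C=C(C=O)[C@H]1C[C@@H]2O[C@]2(C)C(=O)C1 | intermediate (not isolated)
7 | 2-[(1S,3S,6S)-6-methyl-5-oxo-7-oxabicyclo[4.1.0]heptan-3-yl]prop-2-enoic acid | C=C(C(=O)O)[C@H]1C[C@@H]2O[C@]2(C)C(=O)C1 | intermediate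
8 | 6α-iodanyl ketone, acid 7 carrying PhI(OTs) on C6 trans to the side chain | C=C(C(=O)O)[C@H]1C[C@@H]2O[C@]2(C)C(=O)[C@@H]1I(c1ccccc1)OS(=O)(=O)c1ccc(C)cc1 | intermediate (not isolated)
9 | (1R,3S,4S,6S)-3α,4α-epoxy-5-oxo 8,6β-lactone (cis-fused α-methylene-γ-butyrolactone) | C=C1[C@H]2C[C@@H]3O[C@]3(C)C(=O)[C@H]2OC1=O | intermediate
10 | (1R,3S,4R,5S,6S)-3α,4α-epoxy-5β-hydroxy 8,6β-lactone | C=C1[C@H]2C[C@@H]3O[C@]3(C)[C@@H](O)[C@H]2OC1=O | intermediate
11 | (1R,3S,4S,5S,6S)-5β-angeloyloxy-3α,4α-epoxy 8,6β-lactone | C=C1[C@H]2C[C@@H]3O[C@]3(C)[C@@H](OC(=O)/C(C)=C\C)[C@H]2OC1=O | intermediate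
12 | methyl (R)-2,2-dimethyl-1,3-dioxolane-4-carboxylate (from D-mannitol) | COC(=O)[C@H]1COC(C)(C)O1 | starting material
13 | (R)-2-(2,2-dimethyl-1,3-dioxolan-4-yl)propan-2-ol | CC(C)(O)[C@H]1COC(C)(C)O1 | intermediate
14 | (R)-3-methylbutane-1,2,3-triol | CC(C)(O)[C@H](O)CO | intermediate
15 | (S)-1-iodo-3-methylbutane-2,3-diol | CC(C)(O)[C@H](O)CI | intermediate
16 | trilithiated diol, (R)-1-lithio-3-methylbutane-2,3-diol dilithium dialkoxide | [Li]C[C@@H](O[Li])C(C)(C)O[Li] | intermediate (not isolated)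
17 | lithium hemiketal, tetrahedral adduct of 16 at C8 of 11 | C=C1[C@H]2C[C@@H]3O[C@]3(C)[C@@H](OC(=O)/C(C)=C\C)[C@H]2OC1(O[Li])C[C@@H](O[Li])C(C)(C)O[Li] | intermediate (not isolated)
18 | (1R,3S,4S,5S,6S,10R)-5-angeloyloxy-3,4-epoxy-6,10,11-trihydroxybisabol-7(14)-en-8-one | C=C(C(=O)C[C@@H](O)C(C)(C)O)[C@H]1C[C@@H]2O[C@]2(C)[C@@H](OC(=O)/C(C)=C\C)[C@H]1O | intermediate
19 | (1R,3S,4S,5S,6S,8R,10R)-5-angeloyloxy-3,4-epoxybisabol-7(14)-ene-6,8,10,11-tetraol | C=C([C@H](O)C[C@@H](O)C(C)(C)O)[C@H]1C[C@@H]2O[C@]2(C)[C@@H](OC(=O)/C(C)=C\C)[C@H]1O | intermediate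
20 | 10,11-O-dibutylstannylene acetal of 19 | C=C([C@H](O)C[C@H]1O[Sn](CCCC)(CCCC)OC1(C)C)[C@H]1C[C@@H]2O[C@]2(C)[C@@H](OC(=O)/C(C)=C\C)[C@H]1O | intermediate (not isolated)
21 | (1R,3S,4S,5S,6S,8R,10R)-5,10-bis(angeloyloxy)-3,4-epoxybisabol-7(14)-ene-6,8,11-triol | C=C([C@H](O)C[C@@H](OC(=O)/C(C)=C\C)C(C)(C)O)[C@H]1C[C@@H]2O[C@]2(C)[C@@H](OC(=O)/C(C)=C\C)[C@H]1O | intermediate
22 | (1R,3S,4R,5S,6S,8R,10R)-5,10-bis(angeloyloxy)bisabol-7(14)-ene-3,4,6,8,11-pentaol (CNP0108485.1) | C=C([C@H](O)C[C@@H](OC(=O)/C(C)=C\C)C(C)(C)O)[C@H]1C[C@H](O)[C@@](C)(O)[C@@H](OC(=O)/C(C)=C\C)[C@H]1O | target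

**Step count**
Total: 13 steps. Longest linear sequence: 10 steps (steps 1–6 and 10–13, from (S)-carvone); the C5 fragment takes 3 steps (7–9).

**Three steps most likely to fail**

Step 4 (oxidative lactonisation). The acidic iodine reagent may open or rearrange the epoxy ketone before C6 is functionalised. The fallback sets out from 7 and comes back at 9. Acid 7 is treated with LiN(SiMe3)2 and Me3SiCl at −78 °C to give the trimethylsilyl ester–5-silyl enol ether F1. Rubottom oxidation with dimethyldioxirane attacks C6 anti to the side chain and, after mild acidic work-up, gives the 6α-hydroxy keto acid F2 (6-OH trans to the chain). An intramolecular Mitsunobu reaction (PPh3, diisopropyl azodicarboxylate, THF, 0 °C) then closes the lactone with inversion at C6 to give 9.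

Step 10 (fragment union). Organolithium 16 may add in the conjugate sense to the α-methylene lactone, add twice, or lose lithium oxide by β-elimination. The fallback sets out from 11 and comes back at 18. The exocyclic alkene is first masked by aza-Michael addition of dimethylamine (THF, 0 °C) to give the 14-(dimethylamino) lactone F3. Addition of 16 at −78 °C then meets only the lactone carbonyl and gives the amino hydroxy ketone F4. Quaternisation with MeI gives the trimethylammonium iodide F5, and elimination with aqueous NaHCO3 restores the 7(14)-alkene to give 18.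

Step 12 (tin-directed angeloylation). A six-membered 8,10-stannylene or acyl migration could put the ester on O-8 or O-6. The fallback sets out from 19 and comes back at 21. The least hindered secondary hydroxyl (allylic C8–OH) is silylated selectively with Et3SiCl and imidazole at −40 °C to give the 8-O-triethylsilyl ether F6. Yamaguchi angeloylation of C10–OH (the axial, doubly flanked C6–OH and the tertiary C11–OH stay free) gives the silylated bis-angelate F7. HF·pyridine in THF at 0 °C removes the silyl group to give 21.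

Further compounds
F1 | step 4 | trimethylsilyl ester and 5-trimethylsilyl enol ether of acid 7 | C=C(C(=O)O[Si](C)(C)C)[C@H]1C[C@@H]2O[C@]2(C)C(O[Si](C)(C)C)=C1
F2 | step 4 | 6α-hydroxy derivative of keto acid 7 (6-OH trans to the side chain) | C=C(C(=O)O)[C@H]1C[C@@H]2O[C@]2(C)C(=O)[C@@H]1O
F3 | step 10 | 14-(dimethylamino)-7,14-dihydro derivative of lactone 11 | CN(C)CC1[C@H]2C[C@@H]3O[C@]3(C)[C@@H](OC(=O)/C(C)=C\C)[C@H]2OC1=O
F4 | step 10 | 14-(dimethylamino)-7,14-dihydro derivative of enone 18 | CN(C)CC(C(=O)C[C@@H](O)C(C)(C)O)[C@H]1C[C@@H]2O[C@]2(C)[C@@H](OC(=O)/C(C)=C\C)[C@H]1O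
F5 | step 10 | trimethylammonium iodide of F4 | C[N+](C)(C)CC(C(=O)C[C@@H](O)C(C)(C)O)[C@H]1C[C@@H]2O[C@]2(C)[C@@H](OC(=O)/C(C)=C\C)[C@H]1O.[I-]
F6 | step 12 | 8-O-triethylsilyl ether of tetraol 19 | C=C([C@H](O[Si](CC)(CC)CC)C[C@@H](O)C(C)(C)O)[C@H]1C[C@@H]2O[C@]2(C)[C@@H](OC(=O)/C(C)=C\C)[C@H]1O
F7 | step 12 | 8-O-triethylsilyl ether of bis-angelate 21 | C=C([C@H](O[Si](CC)(CC)CC)C[C@@H](OC(=O)/C(C)=C\C)C(C)(C)O)[C@H]1C[C@@H]2O[C@]2(C)[C@@H](OC(=O)/C(C)=C\C)[C@H]1O
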